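## Analysis of the target

Thiocladospolide F is a C2-symmetric bis-macrolide: two identical 12-membered lactones (ring atoms O1 and C1–C11 in chain numbering, primed for the second ring) are joined by one sulfide sulfur on C2 and C2', alpha to each lactone carbonyl. Each half has three stereocentres, C2 (S, the C–S carbon), C5 (S, secondary carbinol) and C11 (R, the methyl carbinol that closes the lactone), and the two halves are homotopic, so one set of operations applied twice serves both. C2 and C5 are 1,4-related across the C4 ketone and C11 is remote from both, so no centre can set another and each must come from the chiral pool or a reagent. The sensitive array is C1(=O)–C2(S)–C3–C4(=O)–C5(OH): sulfur is beta to the C4 ketone, so a base that enolises C3 expels thiolate (retro-sulfa-Michael), the C5 ketol centre epimerises through the same enol, and the thioether excludes ozone, peracids and oxidative carbonyl unmasking. A second difficulty is topological: in a dimer joined at sulfur each carboxyl must lactonise with the hydroxyl of its own chain (12-membered ring) and not with that of the other chain (14-membered ring through sulfur). The plan rests on C4 (ketone) and C5 (carbinol) being adjacent oxygenated carbons, which a nitronate at C4 and an aldehyde at C5 can join; while C4 carries nitro, the acidic site is C4 itself, and a carbanion there finds no leaving group on the neighbouring carbon C3, so sulfur on C2 is out of reach.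

## Retrosynthetic reasoning

Target 24 to bis-lactone 21. The last operations remove two silyl ethers (24 from 23) and, before that, turn two nitro groups into the C4 and C4' ketones (23 from 21). The ketone is unveiled this late because every base-mediated operation must be finished before a beta-thio ketone exists. The unmasking has to be a reductive Nef reaction, since the sulfide forbids the oxidative variants.

Bis-lactone 21 to bis(hydroxy acid) 19. The two C1–O bonds are cut. These are the only ring bonds, and cutting them leaves an open-chain, C2-symmetric precursor in which every C–C bond and every stereocentre is already in place. The forward reaction must acylate each C11 hydroxyl at room temperature without touching the acidic C2–H. The C5 oxygens are silylated so that the six-membered lactone cannot form, and the reaction must pair each carboxyl with the hydroxyl of its own arm.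

Bis(hydroxy acid) 19 to bis(nitro alcohol) 16. This is protecting-group traffic only (19 from 18 from 17 from 16). The carboxyls are carried as allyl esters and the C11 oxygens as PMB ethers, two groups that come off under neutral conditions which a nitroalkane and a thioether tolerate.

Bis(nitro alcohol) 16 to bis(nitroalkane) 8 and two molecules of aldehyde 15. The C4–C5 and C4'–C5' bonds are cut. This is the one place where the molecule divides into a small symmetric core holding the sulfur and both C2 centres, and two identical chain pieces. The polarity is natural for a nitronate acting as an acyl anion at C4, and the new carbinol centre lies on the bond being formed, where a chiral catalyst can set it. The forward step must deprotonate only next to nitro and choose one face of an unbranched aldehyde, twice.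

Bis(nitroalkane) 8 to bis-lactone sulfide 4. Each nitro group is traced to a primary bromide (8 from 7) and each bromo ester to a gamma-lactone (7 from 4, with two molecules of allyl alcohol 5 supplying the two ester groups). The lactone masks C1 and the C4 oxygen at once, and it is opened only after the C–S bonds exist, so no nitronate is ever present next to a leaving group at C2.

Bis-lactone sulfide 4 to hydroxy lactone 1. Both C–S bonds are cut. They are made by SN2 displacement with inversion on the alpha-triflyloxy lactone 2, so the (R)-hydroxy lactone 1 delivers (S) at C2 and C2'. The thioether is thus built on a four-carbon unit at the very start, where losses are cheap.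

Aldehyde 15 to bromide 9 and epoxide 10. The aldehyde is traced to a terminal alkene (15 from 13 from 12), and the C5–C6 bond of the octanal chain (C9–C10 of the target) to the opening of epoxide 10 by Grignard reagent 11, made from bromide 9. The epoxide supplies C11 with its (R) configuration, and the alkene is a one-carbon-longer mask of the aldehyde.

## Alternatives that were turned down

Alternative 1: Double lactonization of a diacid made by Jocic chemistry.
- Disconnection: both C1–O bonds are cut last. One stage earlier each C2–S bond is traced to a Jocic reaction, in which sulfide opens with inversion the dichloro-epoxide formed in base from the trichloromethyl carbinol A3, and the CCl3 carbon becomes C1.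
- Forward key step: the diacid-diol A2 is activated as a bis(mixed anhydride) and both 12-membered lactones are closed to give A1, with C4 and C4' as dioxolanes and C5 and C5' as silyl ethers.
- For: the ketone is an acetal throughout, so no beta-thio ketone ever meets base and the endgame needs only acid. On this point it is stronger than the chosen route, which must pass a Nef reaction. Carboxyl and C–S bond arise in one operation.
- Against: the C–S bonds are made on two fully built chains, each with three stereocentres, under aqueous hydroxide. The second Jocic event needs an alpha-thio carboxylate as nucleophile at a hindered centre, so the most valuable material is spent on the least certain bond. Every chain needs its own asymmetric steps for the carbinol centre and for C5, which lengthens the linear sequence. A dioxolane next to a silyloxy carbon is slow to form and to hydrolyse.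
- Comparison: the ring closure has the same pairing question (12-membered own-arm against 14-membered cross-arm) as step 12 here and gains nothing there. The chosen route pays with the Nef step but puts the C–S bonds on a cheap lactone and builds C4–C5 and C5 of both halves in one catalytic step.

Alternative 2: Double Stetter addition to a bis(alpha-thioacrylate).
- Disconnection: C3–C4 and C3'–C4', so the 1,4-dicarbonyl comes from an acyl anion and an acrylate. The rings are closed afterwards at C9–C10 by metathesis (second-generation Grubbs catalyst) and the alkenes saturated.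
- Forward key step: two molecules of aldehyde A6, turned into acyl anion equivalents by a chiral N-heterocyclic carbene, add to the methylene carbons of bis(acrylate) A5. The ester enolates are protonated at C2 and C2' under catalyst control to give A4.
- For: C4 appears directly as the ketone, C5 comes from the aldehyde, the C2 centres are made catalytically, and the sequence is short. It needs no Nef step, which is a real advantage.
- Against: alpha-silyloxy aldehydes are hindered Stetter donors that can epimerise or lose silyloxide, and an alpha-thio acrylate is an electron-rich, sluggish acceptor. Two enantioselective protonations must occur at the sulfur-bearing carbon. Above all, A4 is the beta-thio ketone with an enolisable C3, formed in a basic carbene medium, so loss of sulfur and scrambling at C2 threaten at once. Metathesis must tolerate the thioether and faces the same pairing question, and the alkene reduction must not be poisoned by sulfur.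
- Comparison: shorter on paper, but several untested demands sit on one step. The chosen route keeps C4 as nitro to stay away from that enolate and uses a key reaction of an established type.

Alternative 3: Iterative ring-contracting Doyle–Kirmse closure on sulfur.
- Disconnection: in each ring S–C2 and C2–C3 are cut together, backwards through a [2,3] shift of a sulfonium ylide. The rings are made one after the other on sulfur.
- Forward key step: the carbene formed from diazoacetate A8 with dirhodium tetraacetate Rh2(OAc)4 is caught by the tethered allyl sulfide. The 13-membered cyclic ylide rearranges, contracting the ring to lactone A7 with sulfur on C2 and a methylidene on C4. The silylethyl group is then removed, the thiol allylated with a second chain, and the sequence repeated.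
- For: each ring is closed on its own, so the pairing problem of every dimer-first plan does not arise. Here it is clearly stronger than the chosen route. Ring, C–S and C–C bond come from one step.
- Against: formation of a 13-membered ylide must beat carbene dimerisation, C–H insertion and attack on the PMB ring. The C2 configuration would depend on a remote centre or a chiral catalyst in a macrocyclic [2,3] shift, for which no reliable control can be claimed. The second round needs a hindered, ester-deactivated sulfide to trap the carbene. The methylidene must be cleaved oxidatively next to a thioether, and the sequence is linear and about twice as long.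
- Comparison: the chosen route gives up the clean answer to pairing, but sets C2 from the chiral pool by SN2 inversion, sets C5 by a known catalytic reaction, and needs no oxidation once sulfur is in place.

Key step: step 8

Assumption: the (4S,4'S)-tert-butyl bis(oxazoline) is taken to be the ligand antipode that sends the nitronate to the Re face of the aldehyde (which gives 5S); if a model reaction shows the opposite sense, the (4R,4'R) ligand is used with nothing else changed.

## Route

Step 1
Reactants: 1 (3R)-3-hydroxyoxolan-2-one [(R)-alpha-hydroxy-gamma-butyrolactone]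
Product: 2 (3R)-2-oxooxolan-3-yl trifluoromethanesulfonate
Conditions: Tf2O, 2,6-lutidine, CH2Cl2, −40 °C; used at once
Reagents that add atoms: trifluoromethanesulfonic anhydride, O=S(=O)(OS(=O)(=O)C(F)(F)F)C(F)(F)F
Why: O-sulfonylation of a secondary alpha-hydroxy lactone; no bond to the stereocentre is touched, so (R) is kept, and alpha-carbonyl triflates are reactive SN2 electrophiles that do not ionise.

Step 2
Reactants: 2 (3R)-2-oxooxolan-3-yl trifluoromethanesulfonate (two equivalents in all)
Product: 4 (3S,3'S)-3,3'-sulfanediylbis(oxolan-2-one), via (3S)-3-sulfanyloxolan-2-one 3 (not isolated)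
Conditions: NaSH (1 equiv), first equiv of 2, DMF, −40 °C; then iPr2NEt, second equiv of 2, −40 → 0 °C, under argon
Reagents that add atoms: sodium hydrosulfide, [Na+].[SH-]
Why: two SN2 displacements of an alpha-carbonyl triflate by sulfur, each with inversion: hydrosulfide gives thiol 3, whose thiolate attacks the second portion of 2, so both centres become (S). NaSH with a hindered amine is used instead of Na2S to keep the medium weakly basic and so suppress elimination to the butenolide and epimerisation of the alpha-thio lactone.

Step 3
Reactants: 4 (3S,3'S)-3,3'-sulfanediylbis(oxolan-2-one); 5 prop-2-en-1-ol, allyl alcohol (12 equiv)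
Product: 7 diallyl (2S,2'S)-2,2'-sulfanediylbis(4-bromobutanoate), via the ring-opened bis(acyloxydibromoborane) 6 (not isolated)
Conditions: BBr3 (3.5 equiv), CH2Cl2, 0 °C → rt; then 5 (12 equiv), 0 °C → rt; NaHCO3 work-up
Reagents that add atoms: boron tribromide, BrB(Br)Br
Why: Lewis-acid opening of a gamma-lactone: boron activates the carbonyl, bromide attacks the O–CH2 carbon (SN2 at C4, no stereocentre involved), and alcoholysis of each acyloxyborane by one molecule of 5 gives the allyl ester, so two molecules of 5 end up in 7 while the rest is used up by the B–Br bonds. Sulfur cannot take part, since that would need a four-membered sulfonium ring, and the BBr3 beyond the two equivalents that open the rings allows for its reversible complex with the sulfide.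

Step 4
Reactants: 7 diallyl (2S,2'S)-2,2'-sulfanediylbis(4-bromobutanoate)
Product: 8 diallyl (2S,2'S)-2,2'-sulfanediylbis(4-nitrobutanoate)
Conditions: NaNO2 (4 equiv), phloroglucinol, DMSO, rt
Reagents that add atoms: sodium nitrite, [Na+].[O-]N=O
Why: Kornblum substitution of primary bromides by nitrite in a dipolar aprotic solvent (attack through nitrogen gives the nitroalkane). Phloroglucinol intercepts the nitrite-ester by-product before it nitrosates the product, and nitrite is too weak a base to touch C2–H.

Step 5
Reactants: 9 6-bromohex-1-ene; 10 (R)-2-methyloxirane [(R)-propylene oxide]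
Product: 12 (2R)-non-8-en-2-ol, via hex-5-en-1-ylmagnesium bromide 11 (not isolated)
Conditions: Mg, THF; then CuI (10 mol %), 10, THF, −30 → 0 °C; aq NH4Cl
Reagents that add atoms: none
Why: copper-catalysed opening of a terminal epoxide by a primary Grignard reagent at the CH2 carbon; the stereocentre of 10 is not involved and becomes C11 (R).

Step 6
Reactants: 12 (2R)-non-8-en-2-ol
Product: 13 1-methoxy-4-({[(2R)-non-8-en-2-yl]oxy}methyl)benzene
Conditions: NaH, 4-methoxybenzyl chloride, Bu4NI (cat.), DMF, 0 °C → rt
Reagents that add atoms: 4-methoxybenzyl chloride, COc1ccc(CCl)cc1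
Why: Williamson etherification of the alkoxide; the C–O bond at the stereocentre is not broken.

Step 7
Reactants: 13 1-methoxy-4-({[(2R)-non-8-en-2-yl]oxy}methyl)benzene
Product: 15 (7R)-7-[(4-methoxybenzyl)oxy]octanal, via (8R)-8-[(4-methoxybenzyl)oxy]nonane-1,2-diol 14 (not isolated)
Conditions: OsO4 (2 mol %), NaIO4 (4 equiv), 2,6-lutidine, dioxane/H2O 3:1, rt
Reagents that add atoms: osmium tetroxide, O=[Os](=O)(=O)=O (catalytic, delivers the oxygen); sodium periodate, [Na+].[O-]I(=O)(=O)=O (reoxidant and cleaving agent)
Why: Lemieux–Johnson cleavage of the terminal alkene (dihydroxylation, then periodate cleavage of diol 14), which removes one carbon and leaves the C8 aldehyde. It is chosen over ozonolysis because ozone attacks the electron-rich PMB ring.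

Step 8
Reactants: 8 diallyl (2S,2'S)-2,2'-sulfanediylbis(4-nitrobutanoate); 15 (7R)-7-[(4-methoxybenzyl)oxy]octanal (3 equiv)
Product: 16 diallyl (2S,2'S)-2,2'-sulfanediylbis[(5S,11R)-5-hydroxy-11-(4-methoxybenzyloxy)-4-nitrododecanoate], mixture of epimers at C4 and C4'
Conditions: Cu(OAc)2·H2O (20 mol %), 2,2'-isopropylidenebis[(4S)-4-tert-butyl-2-oxazoline] (22 mol %), EtOH, 0 °C → rt
Reagents that add atoms: none
Why: Nitroaldol (Henry) addition: acetate on divalent copper deprotonates the CH2NO2 group, which is far more acidic than C2–H of the alpha-thio ester, and the nitronate stays on the metal. The aldehyde binds in the ligand plane, the nitronate carbon C4 is delivered to one carbonyl face through a cyclic transition state, and protonation releases the nitro alcohol and the catalyst. The closest known reaction type is the Cu(OAc)2–bis(oxazoline)-catalysed enantioselective Henry reaction of unbranched aliphatic aldehydes with nitromethane and higher nitroalkanes. No ring is closed; the two C–C bonds C4–C5 and C4'–C5' form independently in the two arms. C5 and C5' are set by the ligand (Re-face attack gives S), because the nearest existing centres, C2 two bonds from the nitronate carbon and C11 six bonds from the aldehyde carbon, are too remote to compete. C4 and C4' form without control and need none, since they become sp2 in step 13. The step needs deprotonation at C4 only, which the acidity gap to C2–H and the absence of any leaving group on C3 secure; because C2 and C11 are already fixed, an arm that adds on the wrong face gives a diastereomer, not an enantiomer, and can be removed. Low temperature and direct silylation in step 9 keep the C5 hydroxyl from lactonising onto the allyl ester.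

Step 9
Reactants: 16 diallyl (2S,2'S)-2,2'-sulfanediylbis[(5S,11R)-5-hydroxy-11-(4-methoxybenzyloxy)-4-nitrododecanoate]
Product: 17 diallyl (2S,2'S)-2,2'-sulfanediylbis[(5S,11R)-5-(tert-butyldimethylsilyloxy)-11-(4-methoxybenzyloxy)-4-nitrododecanoate]
Conditions: TBSCl, imidazole, DMF, rt
Reagents that add atoms: tert-butyldimethylsilyl chloride, CC(C)(C)[Si](C)(C)Cl
Why: silylation of secondary alcohols with a silyl chloride and imidazole, a base too weak to cause retro-Henry cleavage or dehydration. The silyl ethers block the six-membered lactone and the retro-nitroaldol in all later steps.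

Step 10
Reactants: 17 diallyl (2S,2'S)-2,2'-sulfanediylbis[(5S,11R)-5-(tert-butyldimethylsilyloxy)-11-(4-methoxybenzyloxy)-4-nitrododecanoate]
Product: 18 diallyl (2S,2'S)-2,2'-sulfanediylbis[(5S,11R)-5-(tert-butyldimethylsilyloxy)-11-hydroxy-4-nitrododecanoate]
Conditions: DDQ, CH2Cl2/pH 7 buffer, 0 °C → rt
Reagents that add atoms: none
Why: oxidative cleavage of PMB ethers by DDQ (hydride abstraction at the electron-rich benzylic carbon, then hydrolysis). The sulfide is flanked by two esters and therefore electron-poor, and nitro groups, silyl ethers and allyl esters are inert.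

Step 11
Reactants: 18 diallyl (2S,2'S)-2,2'-sulfanediylbis[(5S,11R)-5-(tert-butyldimethylsilyloxy)-11-hydroxy-4-nitrododecanoate]
Product: 19 (2S,2'S)-2,2'-sulfanediylbis[(5S,11R)-5-(tert-butyldimethylsilyloxy)-11-hydroxy-4-nitrododecanoic acid]
Conditions: Pd(PPh3)4 (10 mol %), N-methylaniline, THF, rt
Reagents that add atoms: none
Why: Tsuji–Trost deallylation: zerovalent palladium ionises the allyl esters and N-methylaniline captures the pi-allyl complexes. This scavenger is too weakly basic to form nitronates, so C-allylation at C4 is avoided and the acids are freed without hydroxide.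

Step 12
Reactants: 19 (2S,2'S)-2,2'-sulfanediylbis[(5S,11R)-5-(tert-butyldimethylsilyloxy)-11-hydroxy-4-nitrododecanoic acid]
Product: 21 (3S,3'S)-3,3'-sulfanediylbis[(6S,12R)-6-(tert-butyldimethylsilyloxy)-12-methyl-5-nitrooxacyclododecan-2-one], via the mono-lactone hydroxy acid 20 (not isolated)
Conditions: 2-methyl-6-nitrobenzoic anhydride (MNBA), DMAP, CH2Cl2 (1 mM), rt, slow addition of 19
Reagents that add atoms: none
Why: Shiina macrolactonization: each carboxyl forms a mixed anhydride that a C11 hydroxyl attacks under DMAP catalysis at high dilution, with retention at C11; the C5 silyl ethers exclude the six-membered lactone and the nitro groups keep C3 non-enolisable, so sulfur is not expelled. The first closure can take the hydroxyl of the same arm (12-membered, leading to 21) or of the other arm (14-membered through sulfur), so the connectivity of the product is to be proved by HMBC (C1 carbonyl to H11 of the same spin system) before going on; this is the main open point after the key step.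

Step 13
Reactants: 21 (3S,3'S)-3,3'-sulfanediylbis[(6S,12R)-6-(tert-butyldimethylsilyloxy)-12-methyl-5-nitrooxacyclododecan-2-one]
Product: 23 (3S,3'S)-3,3'-sulfanediylbis[(6S,12R)-6-(tert-butyldimethylsilyloxy)-12-methyloxacyclododecane-2,5-dione], via the disodium bis(nitronate) 22 (not isolated)
Conditions: NaOMe (2.0 equiv), MeOH/THF, 0 °C; then aq TiCl3, NH4OAc (pH 5–6), THF/H2O, 0 °C → rt
Reagents that add atoms: water, O
Why: McMurry's reductive Nef reaction: trivalent titanium reduces the nitronate through the oxime to the imine, which hydrolyses to the ketone; reductive conditions spare the sulfide and both C4 epimers converge. One equivalent of methoxide per nitro group is consumed by the far more acidic C4–H before it can attack a lactone or C2–H, and the ketone first appears in a weakly acidic buffer in which C3 does not enolise.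

Step 14
Reactants: 23 (3S,3'S)-3,3'-sulfanediylbis[(6S,12R)-6-(tert-butyldimethylsilyloxy)-12-methyloxacyclododecane-2,5-dione]
Product: 24 thiocladospolide F, (3S,3'S)-3,3'-sulfanediylbis[(6S,12R)-6-hydroxy-12-methyloxacyclododecane-2,5-dione]
Conditions: HF·pyridine, pyridine/THF, 0 °C → rt
Reagents that add atoms: none
Why: fluoride cleavage of secondary silyl ethers under weakly acidic conditions; pyridinium fluoride is not basic enough to start the retro-sulfa-Michael reaction or to epimerise the ketol centre C5.

## Compound list

1 | (3R)-3-hydroxyoxolan-2-one | O[C@@H]1CCOC1=O | starting material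
2 | (3R)-2-oxooxolan-3-yl trifluoromethanesulfonate | O=S(=O)(O[C@@H]1CCOC1=O)C(F)(F)F | intermediate
3 | (3S)-3-sulfanyloxolan-2-one | S[C@H]1CCOC1=O | intermediate (not isolated)
4 | (3S,3'S)-3,3'-sulfanediylbis(oxolan-2-one) | O=C1OCC[C@@H]1S[C@H]1CCOC1=O | intermediate
5 | prop-2-en-1-ol | C=CCO | starting material
6 | bis(dibromoboryl) (2S,2'S)-2,2'-sulfanediylbis(4-bromobutanoate) | BrCC[C@H](S[C@@H](CCBr)C(=O)OB(Br)Br)C(=O)OB(Br)Br | intermediate (not isolated)
7 | diallyl (2S,2'S)-2,2'-sulfanediylbis(4-bromobutanoate) | BrCC[C@H](S[C@@H](CCBr)C(=O)OCC=C)C(=O)OCC=C | intermediate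
8 | diallyl (2S,2'S)-2,2'-sulfanediylbis(4-nitrobutanoate) | [O-][N+](=O)CC[C@H](S[C@@H](CC[N+](=O)[O-])C(=O)OCC=C)C(=O)OCC=C | intermediate
9 | 6-bromohex-1-ene | C=CCCCCBr | starting material
10 | (R)-2-methyloxirane | C[C@@H]1CO1 | starting material
11 | hex-5-en-1-ylmagnesium bromide | C=CCCCC[Mg]Br | intermediate (not isolated)
12 | (2R)-non-8-en-2-ol | C[C@@H](O)CCCCCC=C | intermediate
13 | 1-methoxy-4-({[(2R)-non-8-en-2-yl]oxy}methyl)benzene | C[C@@H](OCc1ccc(OC)cc1)CCCCCC=C | intermediate
14 | (8R)-8-[(4-methoxybenzyl)oxy]nonane-1,2-diol, both C2 epimers | C[C@@H](OCc1ccc(OC)cc1)CCCCCC(O)CO | intermediate (not isolated)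
15 | (7R)-7-[(4-methoxybenzyl)oxy]octanal | C[C@@H](OCc1ccc(OC)cc1)CCCCCC=O | intermediate
16 | diallyl (2S,2'S)-2,2'-sulfanediylbis[(5S,11R)-5-hydroxy-11-(4-methoxybenzyloxy)-4-nitrododecanoate], C4/C4' epimers | C[C@@H](OCc1ccc(OC)cc1)CCCCC[C@H](O)C([N+](=O)[O-])C[C@H](S[C@@H](CC([N+](=O)[O-])[C@@H](O)CCCCC[C@@H](C)OCc1ccc(OC)cc1)C(=O)OCC=C)C(=O)OCC=C | intermediate
17 | diallyl (2S,2'S)-2,2'-sulfanediylbis[(5S,11R)-5-(tert-butyldimethylsilyloxy)-11-(4-methoxybenzyloxy)-4-nitrododecanoate] | C[C@@H](OCc1ccc(OC)cc1)CCCCC[C@H](O[Si](C)(C)C(C)(C)C)C([N+](=O)[O-])C[C@H](S[C@@H](CC([N+](=O)[O-])[C@@H](O[Si](C)(C)C(C)(C)C)CCCCC[C@@H](C)OCc1ccc(OC)cc1)C(=O)OCC=C)C(=O)OCC=C | intermediate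
18 | diallyl (2S,2'S)-2,2'-sulfanediylbis[(5S,11R)-5-(tert-butyldimethylsilyloxy)-11-hydroxy-4-nitrododecanoate] | C[C@@H](O)CCCCC[C@H](O[Si](C)(C)C(C)(C)C)C([N+](=O)[O-])C[C@H](S[C@@H](CC([N+](=O)[O-])[C@@H](O[Si](C)(C)C(C)(C)C)CCCCC[C@@H](C)O)C(=O)OCC=C)C(=O)OCC=C | intermediate
19 | (2S,2'S)-2,2'-sulfanediylbis[(5S,11R)-5-(tert-butyldimethylsilyloxy)-11-hydroxy-4-nitrododecanoic acid] | C[C@@H](O)CCCCC[C@H](O[Si](C)(C)C(C)(C)C)C([N+](=O)[O-])C[C@H](S[C@@H](CC([N+](=O)[O-])[C@@H](O[Si](C)(C)C(C)(C)C)CCCCC[C@@H](C)O)C(=O)O)C(=O)O | intermediate
20 | (2S,5S,11R)-5-(tert-butyldimethylsilyloxy)-11-hydroxy-4-nitro-2-{[(3S,6S,12R)-6-(tert-butyldimethylsilyloxy)-12-methyl-5-nitro-2-oxooxacyclododecan-3-yl]sulfanyl}dodecanoic acid | C[C@@H]1CCCCC[C@H](O[Si](C)(C)C(C)(C)C)C([N+](=O)[O-])C[C@H](S[C@@H](CC([N+](=O)[O-])[C@@H](O[Si](C)(C)C(C)(C)C)CCCCC[C@@H](C)O)C(=O)O)C(=O)O1 | intermediate (not isolated)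
21 | (3S,3'S)-3,3'-sulfanediylbis[(6S,12R)-6-(tert-butyldimethylsilyloxy)-12-methyl-5-nitrooxacyclododecan-2-one] | C[C@@H]1CCCCC[C@H](O[Si](C)(C)C(C)(C)C)C([N+](=O)[O-])C[C@H](S[C@H]2CC([N+](=O)[O-])[C@@H](O[Si](C)(C)C(C)(C)C)CCCCC[C@@H](C)OC2=O)C(=O)O1 | intermediate
22 | disodium bis(nitronate) of 21 | C[C@@H]1CCCCC[C@H](O[Si](C)(C)C(C)(C)C)C(=[N+]([O-])[O-])C[C@H](S[C@H]2CC(=[N+]([O-])[O-])[C@@H](O[Si](C)(C)C(C)(C)C)CCCCC[C@@H](C)OC2=O)C(=O)O1.[Na+].[Na+] | intermediate (not isolated)
23 | (3S,3'S)-3,3'-sulfanediylbis[(6S,12R)-6-(tert-butyldimethylsilyloxy)-12-methyloxacyclododecane-2,5-dione] | C[C@@H]1CCCCC[C@H](O[Si](C)(C)C(C)(C)C)C(=O)C[C@H](S[C@H]2CC(=O)[C@@H](O[Si](C)(C)C(C)(C)C)CCCCC[C@@H](C)OC2=O)C(=O)O1 | intermediate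
24 | thiocladospolide F | C[C@@H]1CCCCC[C@H](O)C(=O)C[C@H](S[C@H]2CC(=O)[C@@H](O)CCCCC[C@@H](C)OC2=O)C(=O)O1 | target

## Step count and least certain steps

Total step count: 14. Longest linear sequence: 11 steps (steps 1–4 and 8–14, from 1).

Step 8 (key step). The double addition may stay incomplete, because the nitroalkane and not the aldehyde is the limiting partner and the addition is reversible. Face selectivity may erode, because a substituted nitronate is bulkier than that of nitromethane, and because the core of 8 (sulfur flanked by two ester carbonyls) can bind copper outside the chiral ligand and open an unselective pathway. The free C5 hydroxyl may also lactonise onto the allyl ester on standing. Fallback: the addition is made irreversible with a preformed silyl nitronate. It sets out from 8: Me3SiCl and Et3N give the bis(trimethylsilyl nitronate) F1. Fluoride-initiated addition of F1 to 15 (chiral quaternary ammonium bifluoride, THF, −78 °C) passes the silyl group to the new alkoxide and gives the bis(trimethylsilyl ether) F2. Dilute citric acid removes the trimethylsilyl groups and the fallback comes back to the route at 16.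

Step 12. The first ring closure may mispair. Nothing in 19 distinguishes the two C11 hydroxyls, and ring-size statistics do not favour the 12-membered over the 14-membered ring, so closure across the sulfur bridge would lead to an isomeric bicyclic bis-lactone. The only rational lever within the step is temperature, since the larger ring pays more in entropy. Epimerisation at C2 through the activated acyl group and O-acylation of a C4 nitronate formed by DMAP are further risks. Fallback: each ring is closed before the sulfur bridge is made. It sets out from aldehyde 15 and purchased methyl 4-nitrobutanoate. The same Cu(OAc)2–bis(oxazoline) Henry reaction gives methyl (5S,11R)-5-hydroxy-11-(4-methoxybenzyloxy)-4-nitrododecanoate F3. Silylation gives its TBS ether F4, and DDQ gives the C11 alcohol F5. LiOH, then careful acidification, gives the hydroxy acid F6. MNBA lactonization, now with one carboxyl and one hydroxyl only, gives the 12-membered nitro lactone F7. The TiCl3 Nef reaction gives the keto lactone F8, and dehydrogenation with IBX gives the (E)-enone F9. HF·pyridine gives the hydroxy enone F10. Two molecules of F10 and half an equivalent of NaSH in a pH 7–8 buffer undergo two successive sulfa-Michael additions at C2 (beta to the ketone), and the fallback comes back to the route at 24. Its price is that C2 is then set by the macrocycle and by equilibration, not by SN2 inversion.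

Step 13. Methoxide may attack a lactone, silyloxide may be eliminated from the C4 nitronate, the reduction may stall at the oxime, and, once the ketone exists, thiolate may be lost if the pH drifts upward. Fallback: the ketone is reached through the isolated oxime without alkoxide. It sets out from 21: SnCl2, PhSH and Et3N (a divalent tin thiolate) reduce the nitro groups to the bis(oxime) F11. Aqueous TiCl3 at pH 4–5 cleaves the oximes, and the fallback comes back at 23.

Step 2. Triflate may be eliminated to the butenolide, and the alpha-thio lactone may partly epimerise, which would give the meso-type diastereomer of 4. Fallback: the alcohol is activated in place instead of through an isolated triflate. It sets out from 1: a Mitsunobu reaction with thioacetic acid (PPh3, DIAD) gives, with inversion, S-[(3S)-2-oxooxolan-3-yl] ethanethioate F12. Hydrazine acetate frees thiol 3, which is then isolated. A second Mitsunobu reaction of 3 with another molecule of 1 forms the second C–S bond with inversion and comes back at 4.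

Step 3. The boron–sulfide complex may lead to C–S cleavage or epimerisation, HBr may consume allyl alcohol, and the bromo acid may relactonise during work-up. Fallback: opening and esterification are separated. It sets out from 4: HBr in AcOH gives (2S,2'S)-2,2'-sulfanediylbis(4-bromobutanoic acid) F13. Acid-catalysed esterification with 5 (TsOH, toluene, removal of water) comes back at 7.

## Further compounds

F1 | step 8 | diallyl (2S,2'S)-2,2'-sulfanediylbis(4-nitrobutanoate) bis(trimethylsilyl nitronate) | [O-][N+](O[Si](C)(C)C)=CC[C@H](S[C@@H](CC=[N+]([O-])O[Si](C)(C)C)C(=O)OCC=C)C(=O)OCC=C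
F2 | step 8 | diallyl (2S,2'S)-2,2'-sulfanediylbis[(5S,11R)-11-(4-methoxybenzyloxy)-4-nitro-5-(trimethylsilyloxy)dodecanoate] | C[C@@H](OCc1ccc(OC)cc1)CCCCC[C@H](O[Si](C)(C)C)C([N+](=O)[O-])C[C@H](S[C@@H](CC([N+](=O)[O-])[C@@H](O[Si](C)(C)C)CCCCC[C@@H](C)OCc1ccc(OC)cc1)C(=O)OCC=C)C(=O)OCC=C
F3 | step 12 | methyl (5S,11R)-5-hydroxy-11-(4-methoxybenzyloxy)-4-nitrododecanoate | C[C@@H](OCc1ccc(OC)cc1)CCCCC[C@H](O)C([N+](=O)[O-])CCC(=O)OC
F4 | step 12 | methyl (5S,11R)-5-(tert-butyldimethylsilyloxy)-11-(4-methoxybenzyloxy)-4-nitrododecanoate | C[C@@H](OCc1ccc(OC)cc1)CCCCC[C@H](O[Si](C)(C)C(C)(C)C)C([N+](=O)[O-])CCC(=O)OC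
F5 | step 12 | methyl (5S,11R)-5-(tert-butyldimethylsilyloxy)-11-hydroxy-4-nitrododecanoate | C[C@@H](O)CCCCC[C@H](O[Si](C)(C)C(C)(C)C)C([N+](=O)[O-])CCC(=O)OC
F6 | step 12 | (5S,11R)-5-(tert-butyldimethylsilyloxy)-11-hydroxy-4-nitrododecanoic acid | C[C@@H](O)CCCCC[C@H](O[Si](C)(C)C(C)(C)C)C([N+](=O)[O-])CCC(=O)O
F7 | step 12 | (6S,12R)-6-(tert-butyldimethylsilyloxy)-12-methyl-5-nitrooxacyclododecan-2-one | C[C@@H]1CCCCC[C@H](O[Si](C)(C)C(C)(C)C)C([N+](=O)[O-])CCC(=O)O1
F8 | step 12 | (6S,12R)-6-(tert-butyldimethylsilyloxy)-12-methyloxacyclododecane-2,5-dione | C[C@@H]1CCCCC[C@H](O[Si](C)(C)C(C)(C)C)C(=O)CCC(=O)O1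
F9 | step 12 | (3E,6S,12R)-6-(tert-butyldimethylsilyloxy)-12-methyloxacyclododec-3-ene-2,5-dione | C[C@@H]1CCCCC[C@H](O[Si](C)(C)C(C)(C)C)C(=O)/C=C/C(=O)O1
F10 | step 12 | (3E,6S,12R)-6-hydroxy-12-methyloxacyclododec-3-ene-2,5-dione | C[C@@H]1CCCCC[C@H](O)C(=O)/C=C/C(=O)O1
F11 | step 13 | (3S,3'S)-3,3'-sulfanediylbis[(6S,12R)-6-(tert-butyldimethylsilyloxy)-5-(hydroxyimino)-12-methyloxacyclododecan-2-one] | C[C@@H]1CCCCC[C@H](O[Si](C)(C)C(C)(C)C)C(=NO)C[C@H](S[C@H]2CC(=NO)[C@@H](O[Si](C)(C)C(C)(C)C)CCCCC[C@@H](C)OC2=O)C(=O)O1
F12 | step 2 | S-[(3S)-2-oxooxolan-3-yl] ethanethioate | CC(=O)S[C@H]1CCOC1=O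
F13 | step 3 | (2S,2'S)-2,2'-sulfanediylbis(4-bromobutanoic acid) | BrCC[C@H](S[C@@H](CCBr)C(=O)O)C(=O)O
A1 | alternative 1 | bis-lactone of the target skeleton with C4 and C4' as 1,3-dioxolanes and C5 and C5' as tert-butyldimethylsilyl ethers | C[C@@H]1CCCCC[C@H](O[Si](C)(C)C(C)(C)C)C3(OCCO3)C[C@H](S[C@H]2CC4(OCCO4)[C@@H](O[Si](C)(C)C(C)(C)C)CCCCC[C@@H](C)OC2=O)C(=O)O1
A2 | alternative 1 | (2S,2'S)-2,2'-sulfanediylbis[(5S,11R)-5-(tert-butyldimethylsilyloxy)-4,4-(ethylenedioxy)-11-hydroxydodecanoic acid] | C[C@@H](O)CCCCC[C@H](O[Si](C)(C)C(C)(C)C)C1(OCCO1)C[C@H](S[C@@H](CC2(OCCO2)[C@@H](O[Si](C)(C)C(C)(C)C)CCCCC[C@@H](C)O)C(=O)O)C(=O)O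
A3 | alternative 1 | (2R,5S,11R)-5-(tert-butyldimethylsilyloxy)-1,1,1-trichloro-4,4-(ethylenedioxy)dodecane-2,11-diol | O[C@H](CC1(OCCO1)[C@@H](O[Si](C)(C)C(C)(C)C)CCCCC[C@@H](C)O)C(Cl)(Cl)Cl
A4 | alternative 2 | bis[(R)-but-3-en-2-yl] (2S,2'S)-2,2'-sulfanediylbis[(5S)-5-(tert-butyldimethylsilyloxy)-4-oxodec-9-enoate] | C[C@@H](OC(=O)[C@@H](S[C@@H](CC(=O)[C@@H](O[Si](C)(C)C(C)(C)C)CCCC=C)C(=O)O[C@H](C)C=C)CC(=O)[C@@H](O[Si](C)(C)C(C)(C)C)CCCC=C)C=C
A5 | alternative 2 | bis[(R)-but-3-en-2-yl] 2,2'-sulfanediylbis(prop-2-enoate) | C=C(SC(=C)C(=O)O[C@H](C)C=C)C(=O)O[C@H](C)C=C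
A6 | alternative 2 | (2S)-2-(tert-butyldimethylsilyloxy)hept-6-enal | O=C[C@@H](O[Si](C)(C)C(C)(C)C)CCCC=C
A7 | alternative 3 | (3S,6S,12R)-6-(4-methoxybenzyloxy)-12-methyl-5-methylidene-3-{[2-(trimethylsilyl)ethyl]sulfanyl}oxacyclododecan-2-one | C[C@@H]1CCCCC[C@H](OCc2ccc(OC)cc2)C(=C)C[C@H](SCC[Si](C)(C)C)C(=O)O1
A8 | alternative 3 | (2R,8S)-8-(4-methoxybenzyloxy)-9-({[2-(trimethylsilyl)ethyl]sulfanyl}methyl)dec-9-en-2-yl diazoacetate | [N-]=[N+]=CC(=O)O[C@H](C)CCCCC[C@H](OCc1ccc(OC)cc1)C(=C)CSCC[Si](C)(C)C
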